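## Analysis of the target

The target (19) is a β-chamigrene, a spiro[5.5]undecane. Ring A (C1–C6) carries the exocyclic methylene at C1, a secondary bromide at C4 and the gem-dimethyl carbon C5. Ring B (C6, C7–C11) carries a tertiary chloride and a methyl at C9 and a secondary bromide at C10. The four stereocentres are 4S, 6S, 9S and 10S. On ring A the C4 bromide is cis to C7. On ring B the C10 bromide and C9 chloride are trans, bromine on the face of the C5 branch and chlorine on the face of the C1 branch. In the ring B chair that keeps the bulky C5 branch equatorial, both halogens are equatorial and the C9 methyl is axial, which is not the trans-diaxial pattern that halogen addition to a cyclohexene normally gives. The tertiary chloride and the two secondary bromides (one neopentylic) eliminate or ionise with base, Lewis acid or heat, and the 1,1-disubstituted alkene can migrate into the ring under acid, so the halogens belong at the end. The hard points are the adjacent quaternary carbons C5 and C6, the spiro configuration at C6 (stereogenic only through remote substituents) and the neopentylic C4 bromide. The strategy rests on the fact that C5 and C6 both flank C1: a tetrasubstituted enone C1(=O)–C6=C5(CH3) lets one conjugate methylation create C5 and one alkylation of the resulting enolate create C6.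

## Retrosynthetic reasoning

**C9–Cl and C10–Br (19 ⇒ 18).** The two ring B halogens are removed first, back to the C9=C10 alkene of diene 18. They are the most fragile groups, and a trisubstituted alkene accepts a positive bromine and a chloride with the right regiochemistry (chloride at the tertiary carbon). The forward reaction must prefer this alkene over the hindered C1 methylene and must place bromine on the C5 face.

**C4–Br (18 ⇒ 17 ⇒ 16).** The C4 bromide is traced to a C4 alcohol of opposite configuration (17, from silyl ether 16), to be displaced with inversion. This gives the route an oxygen substituent at C4, which can be made enantiopure early, protected, and used as the only control element for the spiro centre.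

**C1=CH2 (16 ⇒ 15).** The methylene is cut to the C1 ketone 15. The ketone is what the ring-forming step leaves behind, so no extra functional group is needed; the forward olefination must cope with a ketone next to two quaternary carbons.

**C5–CH3 and C6–C7 (15 ⇒ 12, through 13 and 14).** This is the central disconnection. Removing one C5 methyl and opening ring B at C6–C7 gives the tetrasubstituted enone 12, whose C6 side chain already holds C11, the Z alkene C10=C9 with its methyl, C8 and a primary chloride at C7. Both quaternary carbons and ring B then arise together. The enolate is generated exactly at C6 by the conjugate addition, and the alkene sits in the only position that fits the later halogenation. The forward step must add methyl to a hindered β-carbon, leave the chloride alone until the enolate is free, and close ring B on the enolate face trans to the C4 oxygen.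

**Enone 12 (12 ⇒ 9 + 10).** The C5–CH3 bond of the enone and its carbonyl position are traced to 1,2-addition of methyllithium (10) to the vinylogous ester 9, followed by acid-induced transposition. The α' oxygen of 9 thereby becomes the C4 oxygen next to the methyl-bearing carbon.

**C4–O (9 ⇒ 8 ⇒ 7 ⇒ 6).** The C–O bond is cut at the only α' methylene of vinylogous ester 6. It is installed as a racemic acetate (7) and made enantiopure by enzymatic hydrolysis (8). A resolution is accepted here, at cheap material, because reagent-controlled hydroxylation of an unsubstituted cyclic enolate is not dependable in enantioselectivity, and oxidants that epoxidise alkenes would touch the side chain.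

**C6–C11 (6 ⇒ 5 ⇒ 4 + 3).** The enol ether is cut to the symmetric 2-substituted dione 5, and its C2–CH2 bond to cyclohexane-1,3-dione (4) and the allylic chloride of 3. The symmetry of the dione removes any regiochemical question in enol ether formation.

**Z alkene (3 ⇒ 2 ⇒ 1).** The Z trisubstituted alkene with two differentiated ends is taken from lactone 1, whose ring fixes the geometry. Reduction gives diol 2 and both hydroxyls become chlorides (3). Only the allylic one reacts with the dione, so no protecting group is needed.

## Alternatives that were turned down

**Alternative 1:** bromo ether relay for ring B.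
- *Disconnection:* C9–Cl is traced to a temporary C9–O bond and C10–Br to a bromoetherification, A1 ⇐ A2.
- *Forward key step:* NBS forms the bromonium ion on C9=C10 of alcohol A2 and the C1 hydroxyl, which can sit under ring B, opens it at C9 to give the bridged ether A1. Later the tertiary C–O bond must be exchanged for C–Cl with retention and C1 reoxidised and methylenated.
- *For:* the bridge forces ring B into a boat in which oxygen and bromine must be anti, and oxygen can reach C9 only from the C1 face. Bromine therefore lands on the C5 face, exactly the diequatorial arrangement of 19. On ring B diastereocontrol it is stronger than the chosen route, whose last step relies on a face preference.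
- *Against:* it does not make the skeleton; A2 would itself come from a ketone such as 15. It adds reduction, cyclisation, ether cleavage, reoxidation and a methylenation of a hindered ketone carrying three halides. The ether cleavage passes through the same bromonium ion and its choice between C9 and C10.
- *Comparison:* the chosen strategy supplies both quaternary carbons and the C4/C6 relation in one flask and reaches 19 about four steps sooner if the direct addition is selective. The relay is kept as the reserve for step 13.

**Alternative 2:** gold-catalysed spirocyclisation onto an enol ether.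
- *Disconnection:* C1–C6, ring A closed from the enol ether alkyne A4.
- *Forward key step:* DTBM-SEGPHOS(AuCl)2 (enantiomer giving (6S)-A3) with AgSbF6 and water activates the terminal alkyne; the enol ether carbon C6 attacks the internal alkyne carbon (6-exo-dig); protodeauration leaves the C1 methylene and hydrolysis leaves the C11 ketone of A3.
- *For:* the methylene is formed directly, so no olefination of a hindered ketone is needed. The step is catalytic and mild, and the chiral ligand offers control of C6 that does not depend on the substrate. On these points it is stronger.
- *Against:* the quaternary C5 must already sit in the tether, so the adjacent-quaternary problem is only moved into the synthesis of A4. A3 has ring B at the wrong oxidation level: a C11 ketone to remove and the alkene at C8=C9 instead of C9=C10, which costs several redox and isomerisation steps on a β,γ-unsaturated ketone. Ligand and C4 stereocentre may be mismatched.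
- *Comparison:* the chosen route pays with a Wittig reaction but forms ring B at its final oxidation level with the alkene where the halogens go.

**Alternative 3:** formyl ketone spiroannulation.
- *Disconnection:* C6–C7 and C10–C11, ring B from formyl ketone A6 and the enone A7.
- *Forward key step:* the formyl-activated C6 of A6 adds to A7 (Et3N); the new methyl ketone condenses with the aldehyde (pyrrolidinium acetate) and dehydrates to the spiro enedione A5.
- *For:* each operation is robust, cheap and scalable; the formyl group guarantees reaction at C6. In reliability per operation it is stronger than the cuprate tandem.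
- *Against:* the gem-dimethyl carbon must be built into A6 beforehand. A5 lacks the C9 methyl, carries oxygen at C9 and has its alkene at C10=C11. Reaching 19 needs a methyl addition selective between two ketones and an alkene transposition before any halogenation. The Michael step has no tether to enforce facial delivery at C6.
- *Comparison:* the chosen strategy brings the C9 methyl and the C9=C10 alkene inside the tether and is clearly shorter after ring formation.

Key step: step 9

## Route

Remark (assumption): the absolute configuration is read as 4S,6S,9S,10S in the numbering of the analysis. Names of the spiro compounds use these locants. Compound 7 is racemic and the route is enantiopure from 8 on.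

**Step 1**
Reactants: 1 4-methyl-5,6-dihydro-2H-pyran-2-one
Product: 2 (2Z)-3-methylpent-2-ene-1,5-diol
Conditions: iBu2AlH (3 equiv), CH2Cl2, −78 → 0 °C; aq. potassium sodium tartrate
Reagents that add atoms: none
Why: Hydride reduction of the unsaturated lactone through the lactol to the allylic diol. The ring fixes the alkene as Z, and this geometry, later C9=C10, is not touched again.

**Step 2**
Reactants: 2 (2Z)-3-methylpent-2-ene-1,5-diol
Product: 3 (2Z)-1,5-dichloro-3-methylpent-2-ene
Conditions: PPh3, NCS, CH2Cl2, −20 °C → rt
Reagents that add atoms: N-chlorosuccinimide, O=C1CCC(=O)N1Cl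
Why: Appel-type chlorination of both primary alcohols by SN2 on the alkoxyphosphonium ions. Primary allylic alcohols of this kind react without allylic transposition or loss of Z geometry.

**Step 3**
Reactants: 4 cyclohexane-1,3-dione; 3 (2Z)-1,5-dichloro-3-methylpent-2-ene
Product: 5 2-[(2Z)-5-chloro-3-methylpent-2-en-1-yl]cyclohexane-1,3-dione
Conditions: KOH (1 equiv), KI (cat.), H2O, rt → 40 °C; then acidify
Reagents that add atoms: none
Why: C-alkylation of the dione enolate in water, where solvation of oxygen favours attack through carbon. Only the allylic chloride is reactive enough, so the homoallylic chloride is kept, and SN2 at the primary allylic carbon keeps the alkene Z.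

**Step 4**
Reactants: 5 2-[(2Z)-5-chloro-3-methylpent-2-en-1-yl]cyclohexane-1,3-dione
Product: 6 2-[(2Z)-5-chloro-3-methylpent-2-en-1-yl]-3-methoxycyclohex-2-en-1-one
Conditions: TMSCHN2, MeOH/toluene, 0 °C → rt
Reagents that add atoms: (trimethylsilyl)diazomethane, C[Si](C)(C)C=[N+]=[N-]
Why: O-methylation of the enolic dione by the diazoalkane gives the vinylogous ester. Neutral conditions avoid acid-induced cyclisation of the enol onto the trisubstituted alkene, and the symmetric dione gives a single product.

**Step 5**
Reactants: 6 2-[(2Z)-5-chloro-3-methylpent-2-en-1-yl]-3-methoxycyclohex-2-en-1-one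
Product: 7 rac-3-[(2Z)-5-chloro-3-methylpent-2-en-1-yl]-4-methoxy-2-oxocyclohex-3-en-1-yl acetate
Conditions: Mn(OAc)3·2H2O, benzene, reflux (water separator)
Reagents that add atoms: manganese triacetate, CC(=O)[O-].CC(=O)[O-].CC(=O)[O-].[Mn+3]
Why: α'-Acetoxylation of an enone through its enolate bound to trivalent manganese, a known reaction of β-alkoxy enones. The CH2 next to the carbonyl is the only α' position, and the new stereocentre forms racemic.

**Step 6**
Reactants: 7 rac-3-[(2Z)-5-chloro-3-methylpent-2-en-1-yl]-4-methoxy-2-oxocyclohex-3-en-1-yl acetate
Product: 8 (6R)-2-[(2Z)-5-chloro-3-methylpent-2-en-1-yl]-6-hydroxy-3-methoxycyclohex-2-en-1-one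
Conditions: lipase from Burkholderia cepacia, phosphate buffer (pH 7)/MTBE, rt, stopped near half conversion
Reagents that add atoms: none
Why: Enzymatic kinetic resolution by enantioselective ester hydrolysis. By the empirical size rule for secondary carbinols (carbonyl side large, CH2 side medium) the R acetate should be the one hydrolysed, while the S enantiomer of 7 stays an ester and is separated. The stereocentre that becomes C4 is fixed here by the enzyme.

**Step 7**
Reactants: 8 (6R)-2-[(2Z)-5-chloro-3-methylpent-2-en-1-yl]-6-hydroxy-3-methoxycyclohex-2-en-1-one
Product: 9 (6R)-6-[(tert-butyldimethylsilyl)oxy]-2-[(2Z)-5-chloro-3-methylpent-2-en-1-yl]-3-methoxycyclohex-2-en-1-one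
Conditions: TBSCl, imidazole, DMF, rt
Reagents that add atoms: tert-butyldimethylsilyl chloride, CC(C)(C)[Si](C)(C)Cl
Why: Standard silylation of a secondary alcohol. The silyl ether blocks base-induced epimerisation through the α-ketol and later serves as the bulky directing group.

**Step 8**
Reactants: 9 (6R)-6-[(tert-butyldimethylsilyl)oxy]-2-[(2Z)-5-chloro-3-methylpent-2-en-1-yl]-3-methoxycyclohex-2-en-1-one; 10 methyllithium
Product: 12 (4R)-4-[(tert-butyldimethylsilyl)oxy]-2-[(2Z)-5-chloro-3-methylpent-2-en-1-yl]-3-methylcyclohex-2-en-1-one, via tertiary allylic alcohol 11 (not isolated)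
Conditions: MeLi, THF, −78 °C; then 1 M HCl, 0 °C
Reagents that add atoms: none
Why: Stork–Danheiser sequence: 1,2-addition to the vinylogous ester carbonyl, then acid hydrolysis of the enol ether with loss of water, which transposes the carbonyl. The carbinol carbon is not involved and keeps its configuration, and the primary chloride is inert to MeLi at −78 °C.

**Step 9**
Reactants: 12 (4R)-4-[(tert-butyldimethylsilyl)oxy]-2-[(2Z)-5-chloro-3-methylpent-2-en-1-yl]-3-methylcyclohex-2-en-1-one; 10 methyllithium
Product: 15 (4R,6R)-4-[(tert-butyldimethylsilyl)oxy]-5,5,9-trimethylspiro[5.5]undec-9-en-1-one, via silyl enol ether 13 (not isolated), via lithium enolate 14 (not isolated)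
Conditions: MeLi, CuI, Et2O, 0 °C (Me2CuLi); 12, TMSCl, THF, −78 → −30 °C; volatiles removed; MeLi, THF, 0 °C → rt; HMPA, rt → 50 °C
Reagents that add atoms: none
Why: Me2CuLi transfers methyl to the β-carbon C5 of the tetrasubstituted enone (π-complex, a transient trivalent copper intermediate, reductive elimination), and TMSCl traps the enolate as 13 and so drives an otherwise sluggish addition; C5 becomes the gem-dimethyl carbon and is not stereogenic. MeLi then first returns MeCu to the cuprate and next cleaves the Si–O bond of 13, which frees the C1(O−)=C6 lithium enolate 14 regiospecifically, an enolate no deprotonation could give. With HMPA the enolate carbon C6 displaces chloride from the primary carbon C7 by SN2, which creates the second quaternary carbon and closes ring B in a 6-exo-tet mode with the enolate double bond outside the new ring; the Z alkene of the tether becomes C9=C10 and holds C7 within reach of C6. The closest known reaction type is cuprate conjugate addition followed by alkylation of the resulting enolate, including its intramolecular (cycloalkylation) form. The new stereocentre C6 is controlled by the C4 silyl ether: in the half-chair of 14 with the silyloxy group equatorial, the axial C5 methyl covers the face cis to oxygen, so C7 bonds axially on the other face through a chair-like transition state and ends trans to the C4 oxygen, whereas the half-chair with axial silyloxy would force C7 into a 1,3-diaxial contact with it. The step needs the cuprate to prefer the enone over the primary chloride, secured by choosing chloride as leaving group, and C- over O-alkylation, secured by ring size (a six-membered ring against an eight-membered enol ether). TMSCl is preferred to a boron Lewis acid as activator because the silyl enol ether can be turned back into a free, nucleophilic lithium enolate.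

**Step 10**
Reactants: 15 (4R,6R)-4-[(tert-butyldimethylsilyl)oxy]-5,5,9-trimethylspiro[5.5]undec-9-en-1-one
Product: 16 tert-butyl{[(4R,6S)-5,5,9-trimethyl-1-methylidenespiro[5.5]undec-9-en-4-yl]oxy}dimethylsilane
Conditions: Ph3PCH3Br, KOtBu, toluene, 100 °C
Reagents that add atoms: methyltriphenylphosphonium bromide, C[P+](c1ccccc1)(c1ccccc1)c1ccccc1.[Br-]
Why: Wittig methylenation; the ylide made with KOtBu in hot toluene is the usual answer to hindered ketones. C6 is quaternary, so enolisation toward C2 cannot damage a stereocentre; the C6 descriptor changes from R to S only because the priorities change.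

**Step 11**
Reactants: 16 tert-butyl{[(4R,6S)-5,5,9-trimethyl-1-methylidenespiro[5.5]undec-9-en-4-yl]oxy}dimethylsilane
Product: 17 (4R,6S)-5,5,9-trimethyl-1-methylidenespiro[5.5]undec-9-en-4-ol
Conditions: TBAF, THF, rt → 50 °C
Reagents that add atoms: none
Why: Fluoride cleaves the Si–O bond of the hindered silyl ether; no stereocentre is touched and both alkenes are inert.

**Step 12**
Reactants: 17 (4R,6S)-5,5,9-trimethyl-1-methylidenespiro[5.5]undec-9-en-4-ol
Product: 18 (4S,6S)-4-bromo-5,5,9-trimethyl-1-methylidenespiro[5.5]undec-9-ene
Conditions: PPh3, CBr4, CH2Cl2, 0 °C → rt
Reagents that add atoms: tetrabromomethane, BrC(Br)(Br)Br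
Why: Appel reaction: the alkoxyphosphonium ion is displaced by bromide in an SN2 step with inversion at C4 (R to S), which puts bromine cis to C7 as in 19. The carbon is neopentylic, and the displacement is expected to run through the ring A chair with the leaving group axial, where bromide enters along the equator.

**Step 13**
Reactants: 18 (4S,6S)-4-bromo-5,5,9-trimethyl-1-methylidenespiro[5.5]undec-9-ene
Product: 19 (4S,6S,9S,10S)-4,10-dibromo-9-chloro-5,5,9-trimethyl-1-methylidenespiro[5.5]undecane
Conditions: NBS, Et4NCl, CH2Cl2, −78 → −20 °C, dark
Reagents that add atoms: N-bromosuccinimide, O=C1CCC(=O)N1Br; tetraethylammonium chloride, CC[N+](CC)(CC)CC.[Cl-]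
Why: Bromonium formation on the more nucleophilic trisubstituted C9=C10 alkene and anti opening by chloride at the tertiary C9 is a known halogen–halide addition. Positive bromine is expected on the ring B face anti to the axial C1 branch (the C5 face), so chloride enters C9 from the C1 side and the two halogens end trans and equatorial as in 19. The C1 methylene is less nucleophilic and flanked by the quaternary C6, which should spare it with one equivalent of reagent at low temperature.

## Compound list

1 | 4-methyl-5,6-dihydro-2H-pyran-2-one | CC1=CC(=O)OCC1 | starting material
2 | (2Z)-3-methylpent-2-ene-1,5-diol | OC/C=C(C)\CCO | intermediate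
3 | (2Z)-1,5-dichloro-3-methylpent-2-ene | ClC/C=C(C)\CCCl | intermediate
4 | cyclohexane-1,3-dione | O=C1CCCC(=O)C1 | starting material
5 | 2-[(2Z)-5-chloro-3-methylpent-2-en-1-yl]cyclohexane-1,3-dione | O=C1CCCC(=O)C1C/C=C(C)\CCCl | intermediate
6 | 2-[(2Z)-5-chloro-3-methylpent-2-en-1-yl]-3-methoxycyclohex-2-en-1-one | COC1=C(C/C=C(C)\CCCl)C(=O)CCC1 | intermediate
7 | rac-3-[(2Z)-5-chloro-3-methylpent-2-en-1-yl]-4-methoxy-2-oxocyclohex-3-en-1-yl acetate (racemic at the acetoxy carbon) | COC1=C(C/C=C(C)\CCCl)C(=O)C(OC(C)=O)CC1 | intermediate
8 | (6R)-2-[(2Z)-5-chloro-3-methylpent-2-en-1-yl]-6-hydroxy-3-methoxycyclohex-2-en-1-one | COC1=C(C/C=C(C)\CCCl)C(=O)[C@H](O)CC1 | intermediate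
9 | (6R)-6-[(tert-butyldimethylsilyl)oxy]-2-[(2Z)-5-chloro-3-methylpent-2-en-1-yl]-3-methoxycyclohex-2-en-1-one | COC1=C(C/C=C(C)\CCCl)C(=O)[C@H](O[Si](C)(C)C(C)(C)C)CC1 | intermediate
10 | methyllithium | [Li]C | starting material
11 | (6R)-6-[(tert-butyldimethylsilyl)oxy]-2-[(2Z)-5-chloro-3-methylpent-2-en-1-yl]-3-methoxy-1-methylcyclohex-2-en-1-ol (C1 epimers, not isolated) | COC1=C(C/C=C(C)\CCCl)C(C)(O)[C@H](O[Si](C)(C)C(C)(C)C)CC1 | intermediate
12 | (4R)-4-[(tert-butyldimethylsilyl)oxy]-2-[(2Z)-5-chloro-3-methylpent-2-en-1-yl]-3-methylcyclohex-2-en-1-one | CC1=C(C/C=C(C)\CCCl)C(=O)CC[C@H]1O[Si](C)(C)C(C)(C)C | intermediate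
13 | tert-butyl{[(1R)-3-[(2Z)-5-chloro-3-methylpent-2-en-1-yl]-2,2-dimethyl-4-[(trimethylsilyl)oxy]cyclohex-3-en-1-yl]oxy}dimethylsilane (not isolated) | C[Si](C)(C)OC1=C(C/C=C(C)\CCCl)C(C)(C)[C@H](O[Si](C)(C)C(C)(C)C)CC1 | intermediate
14 | lithium (4R)-4-[(tert-butyldimethylsilyl)oxy]-2-[(2Z)-5-chloro-3-methylpent-2-en-1-yl]-3,3-dimethylcyclohex-1-en-1-olate (not isolated) | [Li+].[O-]C1=C(C/C=C(C)\CCCl)C(C)(C)[C@H](O[Si](C)(C)C(C)(C)C)CC1 | intermediate
15 | (4R,6R)-4-[(tert-butyldimethylsilyl)oxy]-5,5,9-trimethylspiro[5.5]undec-9-en-1-one | O=C1CC[C@@H](O[Si](C)(C)C(C)(C)C)C(C)(C)[C@]12CCC(C)=CC2 | intermediate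
16 | tert-butyl{[(4R,6S)-5,5,9-trimethyl-1-methylidenespiro[5.5]undec-9-en-4-yl]oxy}dimethylsilane | C=C1CC[C@@H](O[Si](C)(C)C(C)(C)C)C(C)(C)[C@]12CCC(C)=CC2 | intermediate
17 | (4R,6S)-5,5,9-trimethyl-1-methylidenespiro[5.5]undec-9-en-4-ol | C=C1CC[C@@H](O)C(C)(C)[C@]12CCC(C)=CC2 | intermediate
18 | (4S,6S)-4-bromo-5,5,9-trimethyl-1-methylidenespiro[5.5]undec-9-ene | C=C1CC[C@H](Br)C(C)(C)[C@]12CCC(C)=CC2 | intermediate
19 | (4S,6S,9S,10S)-4,10-dibromo-9-chloro-5,5,9-trimethyl-1-methylidenespiro[5.5]undecane | C=C1CC[C@H](Br)C(C)(C)[C@]12CC[C@](C)(Cl)[C@@H](Br)C2 | target

## Step count and least certain steps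

Total: 13 steps. Longest linear sequence: 13 steps, from 1 to 19; 4 enters at step 3 and 10 at steps 8 and 9.

**Step 9 (key step).** The most likely failure is a slow ring closure: the hindered, fully substituted enolate displaces the primary chloride sluggishly, so that proton transfer, loss of HCl from the tether or attack of residual cuprate on the chloride competes. Incomplete facial selectivity at C6 is the second concern. Fallback: setting out from 12, the conjugate addition is stopped at the silyl enol ether 13, which is isolated. NaI in acetone exchanges chloride for iodide and gives the trimethylsilyl enol ether iodide F1. Tetrabutylammonium difluorotriphenylsilicate in THF then frees a naked enolate, without copper or lithium, which closes onto the iodide and comes back to the route at 15.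

**Step 13.** The most likely failure is poor facial selectivity. The bromonium ion on the C1 face can be opened by chloride at C9 in the trans-diaxial sense, the kinetically normal mode for cyclohexene halonium ions, and this leads to the pair epimeric at C9 and C10. Reaction at the C1 methylene and loss of HCl are lesser risks. Fallback (a bromo ether relay of the kind weighed as alternative 1, run on the silyl ether), setting out from 15 and coming back at 19:
- NaBH4 in MeOH reduces the ketone to the C1 alcohol F2. Either C1 epimer serves, because ring A can take the chair that places the hydroxyl anti to C5 and hence under ring B.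
- NBS in CH2Cl2 lets this hydroxyl open the bromonium ion at C9 and gives the bridged bromo ether F3, in which bromine at C10 is necessarily anti to oxygen and on the C5 face.
- TiCl4 in CH2Cl2 at −78 °C ionises the tertiary C9–O bond with participation of the anti bromine and returns chloride to C9 from the oxygen side, with retention, to give the bromo chloro alcohol F4.
- Dess–Martin periodinane gives the ketone F5, and Cp2TiMe2 in toluene at 65 °C, a non-basic methylenation, gives the methylidene silyl ether F6.
- HF·pyridine gives the alcohol F7, and the Appel conditions of step 12 convert F7 into 19.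

**Step 12.** The most likely failure is ionisation of the alkoxyphosphonium ion instead of SN2 at the neopentylic carbon, followed by a 1,2-methyl shift from C5, ring contraction or elimination toward C3. Fallback: setting out from 17, Tf2O and pyridine at −40 °C give the trifluoromethanesulfonate F8. Bu4NBr in toluene at low temperature then displaces it with inversion and comes back to the route at 18. Activation and displacement are separated, and a soluble, non-basic bromide replaces the phosphorus ion pair.

**Step 10.** The most likely failure is enolisation of the ketone by the ylide, or no addition at all, because the carbonyl lies next to two quaternary carbons. Fallback: setting out from 15, Me3SiCH2Li with CeCl3 in THF at −78 °C, a small and weakly basic nucleophile, adds to give the β-hydroxysilane F9. KH in THF then eliminates (Peterson olefination) and comes back to the route at 16.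

**Step 6.** The most likely failure is insufficient discrimination between the enantiomers by the enzyme, or the opposite preference. If the preference is opposite, the unreacted R enantiomer of 7 is collected and methanolysed (K2CO3, MeOH, 0 °C) to 8. If discrimination is poor, the fallback changes from resolution to reagent control: setting out from 6, the sodium enolate (NaN(SiMe3)2, THF, −78 °C) is hydroxylated with an enantiopure camphor-derived N-sulfonyloxaziridine, which comes back to the route directly at 8. The antipode of the reagent is chosen by the sense of induction found, and the enantiomeric purity has to be checked and raised before step 7.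

## Further compounds

F1 | step 9 | tert-butyl{[(1R)-3-[(2Z)-5-iodo-3-methylpent-2-en-1-yl]-2,2-dimethyl-4-[(trimethylsilyl)oxy]cyclohex-3-en-1-yl]oxy}dimethylsilane | C[Si](C)(C)OC1=C(C/C=C(C)\CCI)C(C)(C)[C@H](O[Si](C)(C)C(C)(C)C)CC1
F2 | step 13 | (4R,6R)-4-[(tert-butyldimethylsilyl)oxy]-5,5,9-trimethylspiro[5.5]undec-9-en-1-ol (C1 epimer not fixed) | OC1CC[C@@H](O[Si](C)(C)C(C)(C)C)C(C)(C)[C@]12CCC(C)=CC2
F3 | step 13 | bridged bromo ether with the C1–O–C9 bridge, (10S)-bromide and (4R)-silyl ether (4R,6R,9S,10S; C1 epimer not fixed) | O1C2CC[C@@H](O[Si](C)(C)C(C)(C)C)C(C)(C)[C@]23CC[C@@]1(C)[C@@H](Br)C3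
F4 | step 13 | (4R,6R,9S,10S)-10-bromo-4-[(tert-butyldimethylsilyl)oxy]-9-chloro-5,5,9-trimethylspiro[5.5]undecan-1-ol (C1 epimer not fixed) | OC1CC[C@@H](O[Si](C)(C)C(C)(C)C)C(C)(C)[C@]12CC[C@](C)(Cl)[C@@H](Br)C2
F5 | step 13 | (4R,6R,9S,10S)-10-bromo-4-[(tert-butyldimethylsilyl)oxy]-9-chloro-5,5,9-trimethylspiro[5.5]undecan-1-one | O=C1CC[C@@H](O[Si](C)(C)C(C)(C)C)C(C)(C)[C@]12CC[C@](C)(Cl)[C@@H](Br)C2
F6 | step 13 | {[(4R,6S,9S,10S)-10-bromo-9-chloro-5,5,9-trimethyl-1-methylidenespiro[5.5]undecan-4-yl]oxy}(tert-butyl)dimethylsilane | C=C1CC[C@@H](O[Si](C)(C)C(C)(C)C)C(C)(C)[C@]12CC[C@](C)(Cl)[C@@H](Br)C2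
F7 | step 13 | (4R,6S,9S,10S)-10-bromo-9-chloro-5,5,9-trimethyl-1-methylidenespiro[5.5]undecan-4-ol | C=C1CC[C@@H](O)C(C)(C)[C@]12CC[C@](C)(Cl)[C@@H](Br)C2
F8 | step 12 | (4R,6S)-5,5,9-trimethyl-1-methylidenespiro[5.5]undec-9-en-4-yl trifluoromethanesulfonate | C=C1CC[C@@H](OS(=O)(=O)C(F)(F)F)C(C)(C)[C@]12CCC(C)=CC2
F9 | step 10 | (4R,6R)-4-[(tert-butyldimethylsilyl)oxy]-5,5,9-trimethyl-1-[(trimethylsilyl)methyl]spiro[5.5]undec-9-en-1-ol (C1 epimer not fixed) | C[Si](C)(C)CC1(O)CC[C@@H](O[Si](C)(C)C(C)(C)C)C(C)(C)[C@]12CCC(C)=CC2
F0 | step 6 | none | none
A1 | alternative 1 | bridged bromo ether of the C4 bromide (C1–O–C9 bridge, bromine at C10) | O1[C@H]2CC[C@H](Br)C(C)(C)[C@]23CC[C@@]1(C)[C@@H](Br)C3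
A2 | alternative 1 | (4S)-4-bromo-5,5,9-trimethylspiro[5.5]undec-9-en-1-ol with the spiro centre of 19 | O[C@H]1CC[C@H](Br)C(C)(C)[C@]12CCC(C)=CC2
A3 | alternative 2 | spiro ketone with C11 ketone, C8=C9 alkene, C1 methylene and (4R)-silyl ether | C=C1CC[C@@H](O[Si](C)(C)C(C)(C)C)C(C)(C)[C@]12CC=C(C)CC2=O
A4 | alternative 2 | 1-methoxy-4-methylcyclohexa-1,4-diene carrying at C2 the (3R)-3-[(tert-butyldimethylsilyl)oxy]-2-methylhept-6-yn-2-yl chain | COC1=C(C(C)(C)[C@H](O[Si](C)(C)C(C)(C)C)CCC#C)CC=C(C)C1
A5 | alternative 3 | spiro enedione with C1 ketone, C9 ketone, C10=C11 alkene and (4R)-silyl ether | O=C1CC[C@@H](O[Si](C)(C)C(C)(C)C)C(C)(C)[C@]12CCC(=O)C=C2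
A6 | alternative 3 | (5R)-5-[(tert-butyldimethylsilyl)oxy]-6,6-dimethyl-2-oxocyclohexane-1-carbaldehyde | O=CC1C(=O)CC[C@@H](O[Si](C)(C)C(C)(C)C)C1(C)C
A7 | alternative 3 | but-3-en-2-one | C=CC(C)=O
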